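The plan exploits the oxygenation pattern of ring A. C5, C7 and C8a bear oxygen, C4a bears the C4 acyl carbon and C8 bears the side chain, which is the pattern of a cyclised four-ketide chain. Disconnecting C4a–C8a therefore unravels ring A to a methyl 3,5,7-trioxooctanoate. Its C2 (future C8) already holds the complete diarylheptanoid chain, with the ketone masked as a dioxolane and the (R)-centre set by an asymmetric malonate Michael addition. One magnesium-mediated intramolecular Claisen condensation then forms that bond, closes ring A and aromatises it to the 3-alkyl-2,4,6-trihydroxyacetophenone. Benzoylation, chromone closure, C3 oxidation and deprotection finish the flavonol.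

Key step: step 9

Assumption: the sense of induction in step 4 is assigned by analogy only. The (1S,2S) catalyst is written and both antipodes are commercial, so if correlation of 7 shows the (S)-adduct, the (1R,2R) catalyst is used with nothing else changed.
Remark: 9, 12 and 13 are mixtures of epimers at the malonate carbon, and 13 is also a mixture of enol tautomers. This carbon becomes aromatic in step 9 and is left undefined.
Shorthand in names: "ketal chain" = (2R)-4-[4-(benzyloxy)-3-methoxyphenyl]-1-[2-(2-phenylethyl)-1,3-dioxolan-2-yl]butan-2-yl. "Keto chain" = (3R)-1-[4-(benzyloxy)-3-methoxyphenyl]-5-oxo-7-phenylheptan-3-yl.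

Step 1
Reactants: 1 4-(3-hydroxypropyl)-2-methoxyphenol (dihydroconiferyl alcohol)
Product: 2 3-[4-(benzyloxy)-3-methoxyphenyl]propan-1-ol
Conditions: BnBr (1.1 equiv), K2CO3 (1.5 equiv), acetone, reflux
Reagents that add atoms: benzyl bromide, BrCc1ccccc1
Why: Williamson ether synthesis in which K2CO3 ionises only the phenol, so the primary alcohol stays free for the next step.

Step 2
Reactants: 2 3-[4-(benzyloxy)-3-methoxyphenyl]propan-1-ol
Product: 3 3-[4-(benzyloxy)-3-methoxyphenyl]propanal
Conditions: TEMPO (10 mol%), PhI(OAc)2 (1.1 equiv), CH2Cl2, rt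
Reagents that add atoms: none
Why: Oxoammonium (TEMPO) oxidation of a primary alcohol stops at the aldehyde and spares the benzyl ether and the electron-rich arene.

Step 3
Reactants: 3 3-[4-(benzyloxy)-3-methoxyphenyl]propanal; 4 dimethyl (2-oxo-4-phenylbutyl)phosphonate
Product: 5 (E)-7-[4-(benzyloxy)-3-methoxyphenyl]-1-phenylhept-4-en-3-one
Conditions: LiCl (1.2 equiv), iPr2NEt (1.2 equiv), MeCN, rt
Reagents that add atoms: none
Why: Horner–Wadsworth–Emmons olefination of a stabilised β-ketophosphonate under mild LiCl/amine conditions gives the (E)-enone without self-condensation of the enolisable aldehyde.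

Step 4
Reactants: 5 (E)-7-[4-(benzyloxy)-3-methoxyphenyl]-1-phenylhept-4-en-3-one; 6 dimethyl malonate
Product: 7 dimethyl 2-(keto chain)propanedioate
Conditions: 6 (3 equiv), 1-[(1S,2S)-2-aminocyclohexyl]-3-[3,5-bis(trifluoromethyl)phenyl]thiourea (10 mol%), PhCO2H (10 mol%), toluene, 50 °C
Reagents that add atoms: none
Why: Asymmetric Michael addition under iminium activation, in which the primary amine condenses with the ketone while the thiourea binds the malonate enol and delivers it to the Re face of C5 of the (E)-enone, which sets the only stereocentre of the target as (R).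

Step 5
Reactants: 7 dimethyl 2-(keto chain)propanedioate
Product: 8 dimethyl 2-(ketal chain)propanedioate
Conditions: Me3SiOCH2CH2OSiMe3 (2 equiv), Me3SiOTf (5 mol%), CH2Cl2, −78 to −20 °C; pyridine quench
Reagents that add atoms: 1,2-bis(trimethylsilyloxy)ethane, C[Si](C)(C)OCCO[Si](C)(C)C
Why: Aprotic ketalisation (silylated glycol, catalytic Me3SiOTf) masks the ketone at low temperature without transesterifying the malonate or provoking retro-Michael cleavage, and it is indispensable because the free 1,5-dicarbonyl array would cyclise by aldol or Dieckmann reaction in every later basic step.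

Step 6
Reactants: 8 dimethyl 2-(ketal chain)propanedioate
Product: 9 2-(ketal chain)-3-methoxy-3-oxopropanoic acid (C2 epimers)
Conditions: KOH (1.05 equiv), MeOH–THF, 0 °C to rt; cold dilute HCl to pH 3–4, immediate extraction
Reagents that add atoms: potassium hydroxide, [K+].[OH-]
Why: Selective monosaponification of a malonic diester works because the first carboxylate formed repels hydroxide from the second ester, and the new stereocentre at the malonate carbon is irrelevant.

Step 7
Reactants: 10 (Z)-4-(trimethylsilyloxy)pent-3-en-2-one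
Product: 11 (3Z)-2,4-bis(trimethylsilyloxy)penta-1,3-diene
Conditions: LiN(iPr)2 (1.1 equiv), THF, −78 °C; Me3SiCl (1.2 equiv), −78 °C to rt; non-aqueous work-up
Reagents that add atoms: chlorotrimethylsilane, C[Si](C)(C)Cl
Why: Kinetic enolisation of the methyl ketone and O-silylation is the standard preparation of a 1,3-bis(silyl enol ether), here a neutral equivalent of the acetylacetone dianion.

Step 8
Reactants: 9 2-(ketal chain)-3-methoxy-3-oxopropanoic acid; 11 (3Z)-2,4-bis(trimethylsilyloxy)penta-1,3-diene
Product: 13 methyl 2-(ketal chain)-3,5,7-trioxooctanoate (C2 epimers), via acid chloride 12 (not isolated)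
Conditions: 1-chloro-N,N,2-trimethylprop-1-en-1-amine (1.1 equiv), CH2Cl2, 0 °C; then 11 (1.5 equiv), −78 to 20 °C; pH 7 buffer work-up
Reagents that add atoms: none
Why: Mukaiyama-type C-acylation of a 1,3-bis(silyl enol ether) at its terminal carbon by an acid chloride is used because this non-basic nucleophile cannot be quenched by the acidic malonate C–H, which would protonate a metalated acetylacetone dianion faster than it is acylated, and because the chloroenamine forms the acid chloride without free HCl so that the dioxolane survives.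

Step 9
Reactants: 13 methyl 2-(ketal chain)-3,5,7-trioxooctanoate
Product: 14 1-[3-(ketal chain)-2,4,6-trihydroxyphenyl]ethan-1-one
Conditions: Mg(OMe)2 (4 equiv), MeOH, Ar, rt then reflux; cold dilute HCl to pH 4–5
Reagents that add atoms: none
Why: Mg(OMe)2 turns 13 into a magnesium-bridged polyenolate in which C6 (flanked by the C5 and C7 carbonyl groups) adds to the C1 ester carbonyl, methoxide departs, and the 2-acetylcyclohexane-1,3,5-trione so formed tautomerises at once to the phenol, so that the flavonol C4a–C8a bond, ring A and its full oxygen pattern arise together. The closest known reaction type is the biomimetic intramolecular Claisen (Dieckmann-like) cyclisation of 3,5,7-trioxoalkanoates or their pyrone forms to acylphloroglucinols under magnesium alkoxide. The one ring closes in the 6-exo-trig mode, which is allowed for either enolate form of C6. No stereocentre is created: the epimeric C2 becomes the planar arene carbon that is C8 of the flavonol, and the (R)-centre, one bond outside the ring and without an adjacent carbonyl group, cannot epimerise. The step needs C6-to-C1 Claisen folding to prevail over C2-to-C7 aldol folding and over lactonisation through the C5 enol oxygen; the alkyl group on C2 makes the aldol adduct quaternary and unable to aromatise, both detours are reversible in methanolic methoxide, and only the Claisen path ends in an aromatic magnesium phenolate as thermodynamic sink, while the methyl ester makes alkoxide exchange degenerate. The dioxolane keeps the chain ketone out of the six-ring aldol (from C4) and Dieckmann-type closures that a free 1,5-dicarbonyl array would open.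

Step 10
Reactants: 14 1-[3-(ketal chain)-2,4,6-trihydroxyphenyl]ethan-1-one
Product: 15 1-[4,6-bis(benzyloxy)-2-hydroxy-3-(ketal chain)phenyl]ethan-1-one
Conditions: BnBr (2.1 equiv), K2CO3 (2.5 equiv), DMF, rt
Reagents that add atoms: benzyl bromide, BrCc1ccccc1
Why: Williamson etherification under steric and chelation control, in which the 4-OH (para to the acetyl group) and the unhindered 6-OH react while the 2-OH, wedged between the acetyl group and the branched chain and held in the hydrogen bond to the carbonyl, stays free, which commits the later ring closure to the 8-substituted and not the 6-substituted flavone series.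

Step 11
Reactants: 15 1-[4,6-bis(benzyloxy)-2-hydroxy-3-(ketal chain)phenyl]ethan-1-one
Product: 16 1-[4,6-bis(benzyloxy)-2-hydroxy-3-(ketal chain)phenyl]-3-phenylpropane-1,3-dione
Conditions: LiN(SiMe3)2 (3.5 equiv), THF, −78 to −10 °C; PhCOCl (1.05 equiv), −78 °C to rt; aq NH4Cl
Reagents that add atoms: benzoyl chloride, O=C(Cl)c1ccccc1
Why: Direct C-benzoylation of the lithium phenolate–enolate, the one-flask equivalent of the Baker–Venkataraman O-acylation and acyl migration, gives the 1,3-diketone without first esterifying the hindered phenol, and any O-benzoate formed rearranges to the same product under the excess base.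

Step 12
Reactants: 16 1-[4,6-bis(benzyloxy)-2-hydroxy-3-(ketal chain)phenyl]-3-phenylpropane-1,3-dione
Product: 18 5,7-bis(benzyloxy)-8-(keto chain)-2-phenyl-4H-chromen-4-one, via ketal flavone 17 (not isolated)
Conditions: p-TsOH·H2O (0.2 equiv), toluene, reflux, water separator; then THF, 1 M HCl, rt
Reagents that add atoms: water, O
Why: Acid-catalysed cyclodehydration of the o-hydroxyaryl 1,3-diketone (closing stage of the Baker–Venkataraman flavone synthesis) is run first under water removal so that the only free phenol is consumed in the chromone before aqueous acid hydrolyses the dioxolane, which prevents that phenol from adding to the liberated ketone.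

Step 13
Reactants: 18 5,7-bis(benzyloxy)-8-(keto chain)-2-phenyl-4H-chromen-4-one
Product: 20 5,7-bis(benzyloxy)-3-hydroxy-8-(keto chain)-2-phenyl-4H-chromen-4-one, via flavone epoxide 19 (not isolated)
Conditions: DMDO (acetone solution, 3 equiv), CH2Cl2, 0 °C to rt; then p-TsOH·H2O (cat.), CH2Cl2, rt
Reagents that add atoms: dimethyldioxirane, CC1(C)OO1
Why: Dioxirane epoxidation of the C2=C3 enol-ether bond of a flavone followed by acid-catalysed opening at C2 and loss of H-3 is an established flavone-to-flavonol oxidation, the neutral oxidant leaves the ketone and the ethers alone, and both epoxide diastereomers converge on the same planar product.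

Step 14
Reactants: 20 5,7-bis(benzyloxy)-3-hydroxy-8-(keto chain)-2-phenyl-4H-chromen-4-one
Product: 21 3,5,7-trihydroxy-8-[(3R)-1-(4-hydroxy-3-methoxyphenyl)-5-oxo-7-phenylheptan-3-yl]-2-phenyl-4H-chromen-4-one (CNP0164153.1)
Conditions: H2 (1 atm), Pd/C (10 wt%), EtOAc–THF, rt
Reagents that add atoms: none
Why: Catalytic hydrogenolysis removes the three aryl benzyl ethers under neutral conditions, leaves the tetrasubstituted chromone double bond, the dialkyl ketone and the stereocentre untouched, and avoids the acid that could close the freed 7-OH onto the chain ketone as a chroman ketal.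

Compound list
1 | 4-(3-hydroxypropyl)-2-methoxyphenol | COc1cc(CCCO)ccc1O | starting material
2 | 3-[4-(benzyloxy)-3-methoxyphenyl]propan-1-ol | COc1cc(CCCO)ccc1OCc1ccccc1 | intermediate
3 | 3-[4-(benzyloxy)-3-methoxyphenyl]propanal | COc1cc(CCC=O)ccc1OCc1ccccc1 | intermediate
4 | dimethyl (2-oxo-4-phenylbutyl)phosphonate | COP(=O)(CC(=O)CCc1ccccc1)OC | starting material
5 | (E)-7-[4-(benzyloxy)-3-methoxyphenyl]-1-phenylhept-4-en-3-one | COc1cc(CC/C=C/C(=O)CCc2ccccc2)ccc1OCc1ccccc1 | intermediate
6 | dimethyl malonate | COC(=O)CC(=O)OC | starting material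
7 | dimethyl 2-[(3R)-1-[4-(benzyloxy)-3-methoxyphenyl]-5-oxo-7-phenylheptan-3-yl]propanedioate | COc1cc(CC[C@H](CC(=O)CCc2ccccc2)C(C(=O)OC)C(=O)OC)ccc1OCc1ccccc1 | intermediate
8 | dimethyl 2-[(2R)-4-[4-(benzyloxy)-3-methoxyphenyl]-1-[2-(2-phenylethyl)-1,3-dioxolan-2-yl]butan-2-yl]propanedioate | COc1cc(CC[C@H](CC2(CCc3ccccc3)OCCO2)C(C(=O)OC)C(=O)OC)ccc1OCc1ccccc1 | intermediate
9 | 2-[(2R)-4-[4-(benzyloxy)-3-methoxyphenyl]-1-[2-(2-phenylethyl)-1,3-dioxolan-2-yl]butan-2-yl]-3-methoxy-3-oxopropanoic acid (C2 epimers) | COc1cc(CC[C@H](CC2(CCc3ccccc3)OCCO2)C(C(=O)O)C(=O)OC)ccc1OCc1ccccc1 | intermediate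
10 | (Z)-4-(trimethylsilyloxy)pent-3-en-2-one | CC(=O)/C=C(/C)O[Si](C)(C)C | starting material
11 | (3Z)-2,4-bis(trimethylsilyloxy)penta-1,3-diene | C=C(O[Si](C)(C)C)/C=C(/C)O[Si](C)(C)C | intermediate
12 | methyl 2-(chlorocarbonyl)-substituted analogue of 9: methyl 3-chloro-2-[(2R)-4-[4-(benzyloxy)-3-methoxyphenyl]-1-[2-(2-phenylethyl)-1,3-dioxolan-2-yl]butan-2-yl]-3-oxopropanoate (C2 epimers) | COc1cc(CC[C@H](CC2(CCc3ccccc3)OCCO2)C(C(=O)Cl)C(=O)OC)ccc1OCc1ccccc1 | intermediate
13 | methyl 2-[(2R)-4-[4-(benzyloxy)-3-methoxyphenyl]-1-[2-(2-phenylethyl)-1,3-dioxolan-2-yl]butan-2-yl]-3,5,7-trioxooctanoate (C2 epimers, enol tautomers) | COc1cc(CC[C@H](CC2(CCc3ccccc3)OCCO2)C(C(=O)OC)C(=O)CC(=O)CC(C)=O)ccc1OCc1ccccc1 | intermediate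
14 | 1-{3-[(2R)-4-[4-(benzyloxy)-3-methoxyphenyl]-1-[2-(2-phenylethyl)-1,3-dioxolan-2-yl]butan-2-yl]-2,4,6-trihydroxyphenyl}ethan-1-one | COc1cc(CC[C@H](CC2(CCc3ccccc3)OCCO2)c2c(O)cc(O)c(C(C)=O)c2O)ccc1OCc1ccccc1 | intermediate
15 | 1-{4,6-bis(benzyloxy)-3-[(2R)-4-[4-(benzyloxy)-3-methoxyphenyl]-1-[2-(2-phenylethyl)-1,3-dioxolan-2-yl]butan-2-yl]-2-hydroxyphenyl}ethan-1-one | COc1cc(CC[C@H](CC2(CCc3ccccc3)OCCO2)c2c(OCc3ccccc3)cc(OCc3ccccc3)c(C(C)=O)c2O)ccc1OCc1ccccc1 | intermediate
16 | 1-{4,6-bis(benzyloxy)-3-[(2R)-4-[4-(benzyloxy)-3-methoxyphenyl]-1-[2-(2-phenylethyl)-1,3-dioxolan-2-yl]butan-2-yl]-2-hydroxyphenyl}-3-phenylpropane-1,3-dione | COc1cc(CC[C@H](CC2(CCc3ccccc3)OCCO2)c2c(OCc3ccccc3)cc(OCc3ccccc3)c(C(=O)CC(=O)c3ccccc3)c2O)ccc1OCc1ccccc1 | intermediate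
17 | 5,7-bis(benzyloxy)-8-[(2R)-4-[4-(benzyloxy)-3-methoxyphenyl]-1-[2-(2-phenylethyl)-1,3-dioxolan-2-yl]butan-2-yl]-2-phenyl-4H-chromen-4-one | COc1cc(CC[C@H](CC2(CCc3ccccc3)OCCO2)c2c(OCc3ccccc3)cc(OCc3ccccc3)c3c(=O)cc(-c4ccccc4)oc23)ccc1OCc1ccccc1 | intermediate
18 | 5,7-bis(benzyloxy)-8-[(3R)-1-[4-(benzyloxy)-3-methoxyphenyl]-5-oxo-7-phenylheptan-3-yl]-2-phenyl-4H-chromen-4-one | COc1cc(CC[C@H](CC(=O)CCc2ccccc2)c2c(OCc3ccccc3)cc(OCc3ccccc3)c3c(=O)cc(-c4ccccc4)oc23)ccc1OCc1ccccc1 | intermediate
19 | 2,3-epoxide of 18 (2,3-epoxy-2-phenylchroman-4-one, both epoxide diastereomers) | COc1cc(CC[C@H](CC(=O)CCc2ccccc2)c2c(OCc3ccccc3)cc(OCc3ccccc3)c3c2OC2(c4ccccc4)OC2C3=O)ccc1OCc1ccccc1 | intermediate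
20 | 5,7-bis(benzyloxy)-8-[(3R)-1-[4-(benzyloxy)-3-methoxyphenyl]-5-oxo-7-phenylheptan-3-yl]-3-hydroxy-2-phenyl-4H-chromen-4-one | COc1cc(CC[C@H](CC(=O)CCc2ccccc2)c2c(OCc3ccccc3)cc(OCc3ccccc3)c3c(=O)c(O)c(-c4ccccc4)oc23)ccc1OCc1ccccc1 | intermediate
21 | 3,5,7-trihydroxy-8-[(3R)-1-(4-hydroxy-3-methoxyphenyl)-5-oxo-7-phenylheptan-3-yl]-2-phenyl-4H-chromen-4-one | COc1cc(CC[C@H](CC(=O)CCc2ccccc2)c2c(O)cc(O)c3c(=O)c(O)c(-c4ccccc4)oc23)ccc1O | target

Total steps: 14. Longest linear sequence: 13 (steps 1–6 and 8–14). Step 7 is a one-step side branch.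

Steps most likely to fail

**Step 9.** Ring closure may stall because the ester carbonyl sits next to the branched C2. The chain may then drain away through lactonisation via the C5 enol oxygen, aldol folding or retro-Claisen cleavage. The fallback buys ring A instead of building it.
- It sets out from enone 5, which is combined with commercial 2,4,6-trihydroxyacetophenone in an iminium-catalysed Friedel–Crafts-type Michael addition (9-amino(9-deoxy)epi-quinine, acid co-catalyst).
- The phloroglucinol reacts through its ring carbon as cyclic 1,3-dicarbonyl donors do, and the two free ring positions are equivalent. By analogy with such donors, delivery is expected to the Re face of C5. This gives the keto triol F1, in equilibrium with its chroman hemiketals.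
- 4,6-Di-O-benzylation as in step 10 gives the keto dibenzyl ether F2.
- Ketalisation of the dialkyl ketone as in step 5 follows; the chelated, doubly ortho-substituted aryl ketone stays inert. The material comes back to the route at 15.

**Step 8.** Acylation may be too slow at the crowded acid chloride, which can lose HCl to a ketene instead, and traces of acid may strip the dioxolane. The fallback is an anionic coupling instead of a neutral one, and it needs neither 9 nor 12.
- It sets out from diester 8. Its acidic C–H is removed first with LiN(iPr)2 (1 equiv) so that it can no longer quench the nucleophile.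
- The ester enolate salt is then exposed to an excess of the dilithium salt of commercial acetylacetone (2 LiN(iPr)2, THF, 0 °C to rt).
- Acylation of 1,3-diketone dianions by enolate salts of esters is a known, if slow, reaction type. Mildly acidic work-up comes back to the route at 13 (no new compound, F0).

**Step 4.** Facial selectivity may be poor or iminium formation sluggish, because both flanks of the enone are flexible alkyl chains and the ketone is not a methyl ketone. The fallback uses auxiliary control and forms a different bond to the stereocentre, C3–C4 of the heptane chain instead of C3–malonate.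
- It sets out from aldehyde 3, which undergoes Knoevenagel condensation with 6 (piperidine, AcOH) to the alkylidene malonate F3.
- Commercial 4-phenylbutan-2-one is condensed with SAMP to the hydrazone F4.
- F4 is deprotonated at its methyl group (LiN(iPr)2, THF, −78 °C) and added to F3 in an auxiliary-controlled aza-enolate Michael addition, giving the adduct hydrazone F5.
- Mild hydrolysis (aqueous oxalic acid, Et2O) releases the auxiliary and comes back to the route at 7. SAMP is drawn, and RAMP is taken if the correlation asks for it.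

Further compounds
F1 | step 9 | 1-{3-[(3R)-1-[4-(benzyloxy)-3-methoxyphenyl]-5-oxo-7-phenylheptan-3-yl]-2,4,6-trihydroxyphenyl}ethan-1-one | COc1cc(CC[C@H](CC(=O)CCc2ccccc2)c2c(O)cc(O)c(C(C)=O)c2O)ccc1OCc1ccccc1
F2 | step 9 | 1-{4,6-bis(benzyloxy)-3-[(3R)-1-[4-(benzyloxy)-3-methoxyphenyl]-5-oxo-7-phenylheptan-3-yl]-2-hydroxyphenyl}ethan-1-one | COc1cc(CC[C@H](CC(=O)CCc2ccccc2)c2c(OCc3ccccc3)cc(OCc3ccccc3)c(C(C)=O)c2O)ccc1OCc1ccccc1
F0 | step 8 | none | none
F3 | step 4 | dimethyl 2-{3-[4-(benzyloxy)-3-methoxyphenyl]propylidene}propanedioate | COc1cc(CCC=C(C(=O)OC)C(=O)OC)ccc1OCc1ccccc1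
F4 | step 4 | (E)-hydrazone of 4-phenylbutan-2-one with (S)-1-amino-2-(methoxymethyl)pyrrolidine | COC[C@@H]1CCCN1/N=C(\C)CCc1ccccc1
F5 | step 4 | (S)-1-amino-2-(methoxymethyl)pyrrolidine hydrazone of 7 | COc1cc(CC[C@H](CC(CCc2ccccc2)=NN2CCC[C@H]2COC)C(C(=O)OC)C(=O)OC)ccc1OCc1ccccc1
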